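**Retrosynthetic overview**
1. The (E)-p-coumarate is cut to 4-iodophenol plus the C-4 acrylate (Heck), and the acrylate to the C-4 alcohol.
2. The C-4 carbinol comes from a hydroxyl-directed 1,3-anti reduction of a 4,7-ene-dione, itself made by γ-oxygenation of a β,γ-enone.
3. Key step: the seven-membered ring is made last, by one-carbon ring expansion of a six-five hydrindenone (1,2-alkenyl shift in a β-oxido carbenoid from CH3CHBr2, which brings in C-6 and its methyl).
4. The tertiary carbinol comes from isopropyl addition to a planar dienone, anti to the angular methyl.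
5. The six-membered ring is built on 3-methylcyclopent-2-enone by an enantioselective [4+2] annulation with a silyloxy diene. Ring order: five (bought), six, then seven.

Assumption: the (S)-oxazaborolidinium salt of step 2 is taken to give the (3aR) series; if its facial sense is the reverse, the (R)-catalyst is used and nothing else changes.

The target is (3R,3aS,4S,8aR) in azulene numbering. None of the steps has been run; conditions are proposals from precedent.

**Step 1**
Reactants: 1 (3E)-4-methoxybut-3-en-2-one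
Product: 2 tert-butyl{[(3E)-4-methoxybuta-1,3-dien-2-yl]oxy}dimethylsilane
Conditions: t-BuMe2SiOSO2CF3, Et3N, Et2O, 0 → 25 °C
Reagents that add atoms: tert-butyldimethylsilyl trifluoromethanesulfonate CC(C)(C)[Si](C)(C)OS(=O)(=O)C(F)(F)F
Why: Soft enolisation of the methyl ketone with a silyl triflate and an amine (Danishefsky-type diene synthesis) gives the 2-silyloxy diene; no stereocentre is formed.

**Step 2**
Reactants: 2 tert-butyl{[(3E)-4-methoxybuta-1,3-dien-2-yl]oxy}dimethylsilane; 3 3-methylcyclopent-2-en-1-one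
Product: 5 (3aR)-5-[(tert-butyldimethylsilyl)oxy]-3a-methyl-2,3,3a,4-tetrahydro-1H-inden-1-one, via methoxy cycloadduct 4 (not isolated)
Conditions: (S)-3,3-diphenyl-1-(o-tolyl)tetrahydro-1H,3H-pyrrolo[1,2-c][1,3,2]oxazaborole (20 mol %), HN(SO2CF3)2 (18 mol %), CH2Cl2, −78 → −40 °C; Et3N; then 1,8-diazabicyclo[5.4.0]undec-7-ene (DBU), CH2Cl2, 0 °C
Reagents that add atoms: none
Why: Proposed new method: the triflimide-activated oxazaborolidinium ion binds the enone carbonyl (held by the usual α-C–H···O contact), which lowers the LUMO of the sluggish β-methyl enone and blocks one face, so the CH2 terminus of the silyloxy diene attacks C-3 (Mukaiyama–Michael) and the boron enolate closes onto the methoxy-bearing terminus (net endo [4+2], para orientation), which forms the six-membered ring and sets the quaternary centre C-3a as (R), and DBU then removes methanol by E1cB toward the ketone so that the silyl dienol ether stays intact; closest known reaction type: oxazaborolidinium-catalysed enantioselective Diels–Alder reactions of 2-cyclopentenone and 2-cyclohexenone with silyloxy dienes, not yet shown for a β-alkyl enone that builds a quaternary centre.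

**Step 3**
Reactants: 5 (3aR)-5-[(tert-butyldimethylsilyl)oxy]-3a-methyl-2,3,3a,4-tetrahydro-1H-inden-1-one; 6 isopropylmagnesium chloride
Product: 8 (1R,3aR,7aR)-1-hydroxy-3a-methyl-1-(propan-2-yl)-1,2,3,3a,4,7a-hexahydro-5H-inden-5-one, via silyl dienol ether carbinol 7 (not isolated)
Conditions: i-PrMgCl, CeCl3, THF, −78 °C; pH 7 buffer; crude 7: Bu4NF, THF, 0 → 25 °C; H2O
Reagents that add atoms: none
Why: Organocerium (Imamoto) 1,2-addition to the only free carbonyl (C-5 is masked as the silyl dienol ether) occurs anti to the pseudo-axial angular methyl of the flat dienone and sets C-1 as (R), hydroxyl cis to methyl; fluoride then cleaves the silyl ether and γ-protonation gives the conjugated enone, with C-7a drawn trans (it is finally fixed in step 6, so a 7a-epimer is carried along).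

**Step 4**
Reactants: 8 (1R,3aR,7aR)-1-hydroxy-3a-methyl-1-(propan-2-yl)-1,2,3,3a,4,7a-hexahydro-5H-inden-5-one; 9 1,1-dibromoethane
Product: 11 (3R,3aR,8aR)-3-hydroxy-6,8a-dimethyl-3-(propan-2-yl)-1,2,3,3a,6,8a-hexahydroazulen-7(8H)-one (C-6 epimers), via dibromo diol 10 (not isolated)
Conditions: CH3CHBr2, LiN(i-Pr)2, THF, −95 °C, then 8; n-BuLi, −78 → 0 °C; aq. NH4Cl
Reagents that add atoms: none
Why: Nozaki–Yamamoto β-oxido carbenoid ring expansion: CH3CBr2Li adds to the C-5 carbonyl, Br/Li exchange gives the α-bromo-α-lithio alkoxide, and a 1,2-shift of the alkenyl carbon C-6 (sp2 carbon migrates in preference to the neopentyl-type C-4 methylene) with loss of LiBr inserts the CH3–C unit between C-5 and C-6, and C-protonation of the dienolate gives the seven-membered β,γ-enone; no permanent stereocentre is made.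

**Step 5**
Reactants: 11 (3R,3aR,8aR)-3-hydroxy-6,8a-dimethyl-3-(propan-2-yl)-1,2,3,3a,6,8a-hexahydroazulen-7(8H)-one
Product: 13 (3R,3aR,8aR)-3-hydroxy-6,8a-dimethyl-3-(propan-2-yl)-1,2,3,3a,8,8a-hexahydroazulene-4,7-dione, via C-4 hydroperoxide 12 (not isolated)
Conditions: O2 (1 atm), DBU (0.3 equiv), MeCN, 0 → 25 °C
Reagents that add atoms: dioxygen O=O
Why: Base-mediated autoxidation of a β,γ-unsaturated ketone (as in 5-en-3-one to 4-ene-3,6-dione in steroids): the dienolate is trapped by O2 at the γ-carbon C-4 (the α-carbon C-6 is tertiary and shielded) and Kornblum–DeLaMare fragmentation of the hydroperoxide gives the ene-dione; the C-6 centre disappears and C-3a, now α to a ketone, becomes epimerisable.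

**Step 6**
Reactants: 13 (3R,3aR,8aR)-3-hydroxy-6,8a-dimethyl-3-(propan-2-yl)-1,2,3,3a,8,8a-hexahydroazulene-4,7-dione
Product: 14 (3R,3aS,4S,8aR)-3,4-dihydroxy-6,8a-dimethyl-3-(propan-2-yl)-1,2,3,3a,4,8a-hexahydroazulen-7(8H)-one
Conditions: Me4N[BH(OAc)3], MeCN–AcOH (1:1), −20 → 25 °C
Reagents that add atoms: none
Why: Evans–Saksena hydroxyl-directed reduction: the tertiary C-3 hydroxyl binds boron and delivers hydride inside the molecule to the C-4 carbonyl from its own face, which gives the 1,3-anti diol (4S); only the C-3a epimer with the C-4 carbonyl cis to that hydroxyl (trans ring fusion) can reach the cyclic transition state, so the epimerisable C-3a is funnelled to the trans-fused product, and the remote enone carbonyl C-7 is not reduced.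

**Step 7**
Reactants: 14 (3R,3aS,4S,8aR)-3,4-dihydroxy-6,8a-dimethyl-3-(propan-2-yl)-1,2,3,3a,4,8a-hexahydroazulen-7(8H)-one; 15 prop-2-enoyl chloride
Product: 16 (3R,3aS,4S,8aR)-3-hydroxy-6,8a-dimethyl-7-oxo-3-(propan-2-yl)-1,2,3,3a,4,7,8,8a-octahydroazulen-4-yl prop-2-enoate
Conditions: CH2=CHCOCl, Et3N, 4-(dimethylamino)pyridine (5 mol %), CH2Cl2, −20 → 0 °C
Reagents that add atoms: none
Why: Acylation (nucleophile-catalysed esterification) of the secondary allylic alcohol; the hindered tertiary alcohol does not react and no stereocentre is touched.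

**Step 8**
Reactants: 16 (3R,3aS,4S,8aR)-3-hydroxy-6,8a-dimethyl-7-oxo-3-(propan-2-yl)-1,2,3,3a,4,7,8,8a-octahydroazulen-4-yl prop-2-enoate; 17 4-iodophenol
Product: 18 (3R,3aS,4S,8aR)-3-hydroxy-6,8a-dimethyl-7-oxo-3-(propan-2-yl)-1,2,3,3a,4,7,8,8a-octahydroazulen-4-yl (2E)-3-(4-hydroxyphenyl)prop-2-enoate
Conditions: Pd(OAc)2 (5 mol %), P(o-tol)3 (10 mol %), Et3N, DMF, 80 °C
Reagents that add atoms: none
Why: Mizoroki–Heck arylation of the acrylate gives the (E)-cinnamate through syn insertion and syn β-hydride elimination; the trisubstituted enone alkene is inert and the free phenol is tolerated.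

**Compound list**
1 | (3E)-4-methoxybut-3-en-2-one | CO/C=C/C(C)=O | starting material
2 | tert-butyl{[(3E)-4-methoxybuta-1,3-dien-2-yl]oxy}dimethylsilane | CO/C=C/C(=C)O[Si](C)(C)C(C)(C)C | intermediate
3 | 3-methylcyclopent-2-en-1-one | CC1=CC(=O)CC1 | starting material
4 | (3aR,7S,7aR)-5-[(tert-butyldimethylsilyl)oxy]-7-methoxy-3a-methyl-2,3,3a,4,7,7a-hexahydro-1H-inden-1-one (cis-fused cycloadduct) | CC(C)(C)[Si](C)(C)OC1=C[C@H](OC)[C@H]2[C@](C)(CCC2=O)C1 | intermediate
5 | (3aR)-5-[(tert-butyldimethylsilyl)oxy]-3a-methyl-2,3,3a,4-tetrahydro-1H-inden-1-one | CC(C)(C)[Si](C)(C)OC1=CC=C2[C@](C)(CCC2=O)C1 | intermediate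
6 | isopropylmagnesium chloride | CC(C)[Mg]Cl | starting material
7 | (1R,3aR)-5-[(tert-butyldimethylsilyl)oxy]-3a-methyl-1-(propan-2-yl)-2,3,3a,4-tetrahydro-1H-inden-1-ol | CC(C)(C)[Si](C)(C)OC1=CC=C2[C@](C)(CC[C@@]2(O)C(C)C)C1 | intermediate
8 | (1R,3aR,7aR)-1-hydroxy-3a-methyl-1-(propan-2-yl)-1,2,3,3a,4,7a-hexahydro-5H-inden-5-one | O=C1C=C[C@@H]2[C@](C)(CC[C@@]2(O)C(C)C)C1 | intermediate
9 | 1,1-dibromoethane | CC(Br)Br | starting material
10 | (1R,3aR,7aR)-5-(1,1-dibromoethyl)-3a-methyl-1-(propan-2-yl)-2,3,3a,4,5,7a-hexahydro-1H-indene-1,5-diol (C-5 epimers, present as dilithium alkoxide) | CC(Br)(Br)C1(O)C=C[C@@H]2[C@](C)(CC[C@@]2(O)C(C)C)C1 | intermediate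
11 | (3R,3aR,8aR)-3-hydroxy-6,8a-dimethyl-3-(propan-2-yl)-1,2,3,3a,6,8a-hexahydroazulen-7(8H)-one (C-6 epimers) | CC1C=C[C@@H]2[C@](C)(CC[C@@]2(O)C(C)C)CC1=O | intermediate
12 | (3R,3aS,8aR)-4-hydroperoxy-3-hydroxy-6,8a-dimethyl-3-(propan-2-yl)-1,2,3,3a,4,8a-hexahydroazulen-7(8H)-one (C-4 epimers) | CC1=CC(OO)[C@@H]2[C@](C)(CC[C@@]2(O)C(C)C)CC1=O | intermediate
13 | (3R,3aR,8aR)-3-hydroxy-6,8a-dimethyl-3-(propan-2-yl)-1,2,3,3a,8,8a-hexahydroazulene-4,7-dione | CC1=CC(=O)[C@@H]2[C@](C)(CC[C@@]2(O)C(C)C)CC1=O | intermediate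
14 | (3R,3aS,4S,8aR)-3,4-dihydroxy-6,8a-dimethyl-3-(propan-2-yl)-1,2,3,3a,4,8a-hexahydroazulen-7(8H)-one | CC1=C[C@H](O)[C@@H]2[C@](C)(CC[C@@]2(O)C(C)C)CC1=O | intermediate
15 | prop-2-enoyl chloride | C=CC(Cl)=O | starting material
16 | (3R,3aS,4S,8aR)-3-hydroxy-6,8a-dimethyl-7-oxo-3-(propan-2-yl)-1,2,3,3a,4,7,8,8a-octahydroazulen-4-yl prop-2-enoate | CC1=C[C@H](OC(=O)C=C)[C@@H]2[C@](C)(CC[C@@]2(O)C(C)C)CC1=O | intermediate
17 | 4-iodophenol | Oc1ccc(I)cc1 | starting material
18 | (3R,3aS,4S,8aR)-3-hydroxy-6,8a-dimethyl-7-oxo-3-(propan-2-yl)-1,2,3,3a,4,7,8,8a-octahydroazulen-4-yl (2E)-3-(4-hydroxyphenyl)prop-2-enoate | CC1=C[C@H](OC(=O)/C=C/c2ccc(O)cc2)[C@@H]2[C@](C)(CC[C@@]2(O)C(C)C)CC1=O | target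

**Step count**
Total: 8 steps. Longest linear sequence: 8 steps (1 to 18); the other starting materials enter directly.

**Three steps most likely to fail**

Step 2 (the new method). The β-methyl enone may be too unreactive, diene 2 may not survive the acid catalyst, or the ee may be low. The fallback uses known chemistry and sets out from 2 and 3. The uncatalysed Diels–Alder reaction under high pressure (12 kbar, CH2Cl2, 25 °C), the established way to make β-alkyl cycloalkenones react with alkoxy dienes, gives the racemic cycloadduct, that is 4 together with its mirror image (3aS,7R,7aS)-5-[(tert-butyldimethylsilyl)oxy]-7-methoxy-3a-methyl-2,3,3a,4,7,7a-hexahydro-1H-inden-1-one F1. DBU then gives the racemic dienone, that is 5 and its enantiomer (3aS)-5-[(tert-butyldimethylsilyl)oxy]-3a-methyl-2,3,3a,4-tetrahydro-1H-inden-1-one F2. Preparative chromatography on a chiral stationary phase separates them, and the fallback comes back to the route at 5.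

Step 4. The carbenoid may enolise 8, the free hydroxyl costs base, and the C-4 methylene might migrate instead of the alkenyl carbon. The fallback fixes the regiochemistry through a defined enol ether and sets out from 8. Conjugate hydrosilylation (Et3SiH, RhCl(PPh3)3) gives (1R,3aR,7aR)-3a-methyl-1-(propan-2-yl)-5-[(triethylsilyl)oxy]-2,3,3a,4,7,7a-hexahydro-1H-inden-1-ol F3. Furukawa ethylidenation (Et2Zn, CH3CHI2) gives the siloxycyclopropane with CH–CH3 bridged across C-5 and C-6 of F3 F4. FeCl3 in DMF followed by NaOAc (Ito–Saegusa ring expansion by alkoxy-radical β-scission, chlorination and dehydrochlorination) gives (3R,3aR,8aR)-3-hydroxy-6,8a-dimethyl-3-(propan-2-yl)-1,2,3,3a,4,8a-hexahydroazulen-7(8H)-one F5. Allylic oxidation of its C-4 methylene (t-BuOOH, Rh2(C6H10NO)4, dirhodium tetracaprolactamate) gives the ene-dione, and the fallback comes back to the route at 13.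

Step 5. Oxygen may attack the α-carbon, the hydroperoxide anion may epoxidise the ene-dione, or DBU may trigger retro-aldol opening of the β-hydroxy ketone. The fallback sets out from 11. Epoxidation with 3-chloroperbenzoic acid (NaHCO3, CH2Cl2) gives (3R,3aS,8aR)-4,5-epoxy-3-hydroxy-6,8a-dimethyl-3-(propan-2-yl)octahydroazulen-7(1H)-one F6. Et3N opens the β,γ-epoxy ketone by E1cB to (3R,3aS,8aR)-3,4-dihydroxy-6,8a-dimethyl-3-(propan-2-yl)-1,2,3,3a,4,8a-hexahydroazulen-7(8H)-one as C-4 epimers F7. Dess–Martin periodinane oxidises the secondary allylic alcohol, and the fallback comes back to the route at 13.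

**Further compounds**
F1 | step 2 | (3aS,7R,7aS)-5-[(tert-butyldimethylsilyl)oxy]-7-methoxy-3a-methyl-2,3,3a,4,7,7a-hexahydro-1H-inden-1-one | CC(C)(C)[Si](C)(C)OC1=C[C@@H](OC)[C@@H]2[C@@](C)(CCC2=O)C1
F2 | step 2 | (3aS)-5-[(tert-butyldimethylsilyl)oxy]-3a-methyl-2,3,3a,4-tetrahydro-1H-inden-1-one | CC(C)(C)[Si](C)(C)OC1=CC=C2[C@@](C)(CCC2=O)C1
F3 | step 4 | (1R,3aR,7aR)-3a-methyl-1-(propan-2-yl)-5-[(triethylsilyl)oxy]-2,3,3a,4,7,7a-hexahydro-1H-inden-1-ol | CC[Si](CC)(CC)OC1=CC[C@@H]2[C@](C)(CC[C@@]2(O)C(C)C)C1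
F4 | step 4 | siloxycyclopropane with CH–CH3 bridged across C-5 and C-6 of F3, C-5 keeping OSiEt3 (cyclopropane epimers) | CC1C2(O[Si](CC)(CC)CC)C[C@@]3(C)CC[C@@](O)(C(C)C)[C@@H]3CC12
F5 | step 4 | (3R,3aR,8aR)-3-hydroxy-6,8a-dimethyl-3-(propan-2-yl)-1,2,3,3a,4,8a-hexahydroazulen-7(8H)-one | CC1=CC[C@@H]2[C@](C)(CC[C@@]2(O)C(C)C)CC1=O
F6 | step 5 | (3R,3aS,8aR)-4,5-epoxy-3-hydroxy-6,8a-dimethyl-3-(propan-2-yl)octahydroazulen-7(1H)-one (epoxide and C-6 epimers) | CC1C2OC2[C@@H]3[C@](C)(CC[C@@]3(O)C(C)C)CC1=O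
F7 | step 5 | (3R,3aS,8aR)-3,4-dihydroxy-6,8a-dimethyl-3-(propan-2-yl)-1,2,3,3a,4,8a-hexahydroazulen-7(8H)-one (C-4 epimers) | CC1=CC(O)[C@@H]2[C@](C)(CC[C@@]2(O)C(C)C)CC1=O
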